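Before south is charged, one thing has to be chosen: what carries over from Wednesday's run, its percent of charge per minute or its mM per minute? Wednesday's run had twice the starting material of south, at the same temperature and with the same enzyme.

| flask | starting material | second substrate | free enzyme | temperature | remark | time |
|---|---|---|---|---|---|---|
| Tuesday's | 10 mM | 20 mM | 2 µM | 2 °C | run made earlier |  |
| Wednesday's | 40 mM | 20 mM | 2 µM | 22 °C | run made earlier |  |
| Friday's | 20 mM | 20 mM | 4 µM | 2 °C | run made earlier |  |
| south | 20 mM | 20.0 mM | 2.0 µM | 22 °C |  | 100 min |
| south-west | 20 mM | 20.0 mM | 2.0 µM | 7 °C |  | 100 min |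
| east | 20 mM | 20.0 mM | 2.0 µM | 37 °C |  | 100 min |

| run | time / min | target / % |
|---|---|---|
| Tuesday's | 15.0 | 2.7 |
| Tuesday's | 30.0 | 7.3 |
| Tuesday's | 60.0 | 10.2 |
| Tuesday's | 150 | 28.1 |
| Wednesday's | 8.00 | 4.0 |
| Wednesday's | 20.0 | 4.8 |
| Wednesday's | 40.0 | 8.8 |
| Wednesday's | 60.0 | 14.7 |
| Friday's | 40.0 | 8.6 |
| Friday's | 80.0 | 19.5 |
| Friday's | 150 | 36.8 |

(readings scatter by 1 percentage point)

1. the flask with the highest amount of target, in percent of the starting material charged ("all alike" if they lie within 1.5 percentage points) (south / south-west / east / all alike)
2. final target, as a percentage of the starting material charged, in south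
3. final target, as a percentage of the starting material charged, in south-west
4. final target, as a percentage of the starting material charged, in east

The scale for this choice is the charge factor: percent of charge per minute per unit of enzyme at a doubled charge, over the same at the single charge. A first-order flask, where the fraction converted per minute ignores the charge, sits at 1; a saturated flask, where mM per minute ignores the charge, sits at 0.5. Tuesday's and Friday's runs, both at 2 °C, give 0.655 as a reading, provided the rate follows the enzyme.

The first chemist holds to the first-order mark of the scale, a charge factor of 1. No run compares charges at 22 °C, she says, so Wednesday's last reading carries over as it stands, and south reaches 24.5%. The second chemist made the forecast and takes the cold reading seriously: “Doubling the starting material raises the rate only 1.3-fold”. My own division of Wednesday's percent per minute by the charge factor gives 37.4% for south. The forecast, integrating its own rate law, says 39% (range 33% to 46%) for south, 17% for south-west and 68% for east, and names east as the highest.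

South gives 29.2%, south-west 17.5% and east 94.3%, so east is highest, as forecast. South lies nearer the first chemist, 4.7 percentage points from her number against 9.8 points from the forecast, while the forecast holds in the cold, at south-west. In south at 100 min, complex B, the resting state there, holds 66.5% of the catalyst charged, against 13.7% in complex A. Wednesday's run and south put the charge factor at 0.840 at 22 °C, above the cold reading. Applied to Tuesday's run at its last reading, 27.4% without scatter, the cold factor gives 17.9% for a charge of 20 mM; that run so recharged stands at 18.5%.

    free enzyme → unfolded enzyme (k = 3.13 × 10⁻⁴ min⁻¹, Ea = 192 kJ mol⁻¹)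
    starting material + free enzyme ⇌ complex A (K = 95.0 L mol⁻¹, k = 1.25 × 10⁵ L mol⁻¹ s⁻¹, Ea = 15.0 kJ mol⁻¹, ΔH = −59.0 kJ mol⁻¹)
    complex A → free enzyme + target (k = 959 min⁻¹, Ea = 79.0 kJ mol⁻¹)
    second substrate + free enzyme ⇌ complex B (K = 2990 L mol⁻¹, k = 45500 L mol⁻¹ s⁻¹, Ea = 33.0 kJ mol⁻¹, ΔH = 28.0 kJ mol⁻¹)
    complex B → free enzyme + second product (k = 203 min⁻¹, Ea = 72.0 kJ mol⁻¹)
    starting material → decomposition product (k = 1.14 × 10⁻⁴ min⁻¹, Ea = 103 kJ mol⁻¹)
    complex A → spent catalyst (k = 0.0591 min⁻¹, Ea = 83.0 kJ mol⁻¹)
    (constants at 37 °C)

(The readings stem from a simulated flask with constants of no real substance; scatter was added.)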